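**Plan**
- Retrosynthesis: the tertiary C–Br/CH2Cl pair is traced back to an exocyclic methylene, the chlorovinyl group to a vinyl group, and the two secondary chlorides to C–OH and C–Si. Two ring bonds are then cut together: CH(heteroatom)–C(=CH2) and CH(OH)–C(CH3)(vinyl).
- Enabling feature: in the cyclohexane the two CHCl carbons flank one CH2, so this C3 unit is a masked malondialdehyde, used here as a β-silyl acrolein. The two fully substituted carbons, CBr(CH2Cl) and C(CH3)(chlorovinyl), flank the other CH2, so one can arrive as an alkenyl nucleophile and the other as the γ-carbon of an (E)-allylboronate.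
- Forward: a linear C7 alkenyl/allyl bis-boronate (4 steps) and a silyl enal (1 step) are joined in step 6 by rhodium 1,4-addition followed by intramolecular allylboration, which closes the only ring.
- Then: Tamao–Fleming oxidation, double Appel chlorination, chloro-acetoxylation of the methylene, ozonolysis, Takai chloro-olefination, and acetate-to-bromide exchange.
- Stereochemistry: the C–Si centre comes from a chiral diene–rhodium catalyst; the carbinol and the quaternary carbon are relayed through the chair allylboration transition state with E-alkene geometry; both chlorides arise by inversion.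
- The C–Br centre comes from anti chloro-acetoxylation and chloronium-assisted substitution with retention; the E-chloroalkene comes from the Takai reaction.

Key step: step 6

Assumption (chemistry): the enantiomer of the chiral diene used in step 6 is the one that gives the (S)-configured C–Si centre of 12; the sense of induction is taken by analogy with β-silyl enones and would be confirmed at 13.

Step 1
Reactants: 1 ethynylmagnesium bromide; 2 2,3-dibromoprop-1-ene
Product: 3 2-bromopent-1-en-4-yne
Conditions: CuBr (5 mol%), THF, 0 °C to rt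
Reagents that add atoms: none
Why: Copper-catalysed SN2 coupling of the alkynyl Grignard reagent at the allylic (not the vinylic) C–Br bond should give the skipped enyne; no stereocentre is formed.

Step 2
Reactants: 3 2-bromopent-1-en-4-yne
Product: 5 (2E)-5-bromo-3-methylhexa-2,5-dien-1-ol, via alkenylalane 4 (not isolated)
Conditions: Me3Al, Cp2ZrCl2 (cat.), CH2Cl2, 0 °C to rt; then (CH2O)n, THF
Reagents that add atoms: trimethylaluminium, C[Al](C)C; formaldehyde (as paraformaldehyde), C=O
Why: Negishi zirconium-catalysed syn-carboalumination of the terminal alkyne places CH3 and Al cis, and hydroxymethylation of the alkenylalane with retention should fix the E-trisubstituted alkene.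

Step 3
Reactants: 5 (2E)-5-bromo-3-methylhexa-2,5-dien-1-ol
Product: 6 (2E)-3-methyl-5-(4,4,5,5-tetramethyl-1,3,2-dioxaborolan-2-yl)hexa-2,5-dien-1-ol
Conditions: B2pin2, PdCl2(dppf) (3 mol%), KOAc, dioxane, 80 °C
Reagents that add atoms: bis(pinacolato)diboron, CC1(C)OB(OC1(C)C)B1OC(C)(C)C(C)(C)O1
Why: Miyaura borylation of the 2-bromo-1-alkene should proceed without touching the free allylic alcohol or the trisubstituted alkene.

Step 4
Reactants: 6 (2E)-3-methyl-5-(4,4,5,5-tetramethyl-1,3,2-dioxaborolan-2-yl)hexa-2,5-dien-1-ol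
Product: 7 2,2'-[(2E)-3-methylhexa-2,5-diene-1,5-diyl]bis(4,4,5,5-tetramethyl-1,3,2-dioxaborolane)
Conditions: B2pin2, Pd(MeCN)4(BF4)2 (5 mol%), DMSO/MeOH, rt
Reagents that add atoms: bis(pinacolato)diboron, CC1(C)OB(OC1(C)C)B1OC(C)(C)C(C)(C)O1
Why: Palladium-catalysed direct borylation of the allylic alcohol through an η3-allyl intermediate should give the linear (E)-allylboronate, the alkenylboronate being inert in the absence of base.

Step 5
Reactants: 8 3,3-diethoxyprop-1-yne; 9 benzyl(dimethyl)silane
Product: 11 (2E)-3-[benzyl(dimethyl)silyl]prop-2-enal, via vinylsilane acetal 10 (not isolated)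
Conditions: Pt2(dvds)3 (0.1 mol%), P(t-Bu)3, THF, rt; then 1 M HCl, THF
Reagents that add atoms: water, O
Why: Platinum-catalysed syn β-hydrosilylation of the terminal alkyne should give the E-vinylsilane, and mild acetal hydrolysis then frees the enal.

Step 6
Reactants: 7 2,2'-[(2E)-3-methylhexa-2,5-diene-1,5-diyl]bis(4,4,5,5-tetramethyl-1,3,2-dioxaborolane); 11 (2E)-3-[benzyl(dimethyl)silyl]prop-2-enal
Product: 13 (1R,2S,5S)-5-[benzyl(dimethyl)silyl]-2-ethenyl-2-methyl-4-methylidenecyclohexan-1-ol, via silyl aldehyde 12 (not isolated)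
Conditions: [RhCl(C2H4)2]2 (2.5 mol%), chiral diene (2,5-diphenylbicyclo[2.2.2]octa-2,5-diene, one enantiomer, 5.5 mol%), KOH (0.3 equiv), dioxane/H2O 10:1, 30 °C
Reagents that add atoms: none
Why: Proposed new method: hydroxo-rhodium should transmetalate the sp2 C–B bond of 7, the alkenyl-rhodium adds 1,4 to enal 11, and water protonates the oxa-π-allyl rhodium to free aldehyde 12, whose pendant (E)-allylboronate then attacks the new C=O through a closed Zimmerman–Traxler chair, so both ring bonds form in one flask. The closest known reaction types are the Hayashi–Miyaura asymmetric 1,4-addition of alkenylboron reagents to β-silyl enones and the intramolecular allylboration of ω-oxo allylboronates; joining them in one domino is the new element. The carbocycle closes by γ-addition of the allylboronate to the tethered aldehyde, a six-membered chair carbocycle fused to the six-membered boron chair. The C–Si stereocentre is set by the chiral diene–rhodium catalyst, and the carbinol and quaternary carbons are relayed from it: aldehyde chain and silyl group equatorial (OH cis to Si), and the E-alkene puts the ring CH2 equatorial and CH3 axial (CH3 cis to OH, vinyl trans). The step needs 1,4- over 1,2-addition (diene ligand), alkenyl- over allyl-boron transmetalation (sp2 versus hindered sp3 boronate held as its hydroxy-ate complex), and no intermolecular allylboration of the conjugated aldehyde of 11 beforehand (γ,γ-disubstituted allyl pinacolboronates are sluggish intermolecularly but fast intramolecularly).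

Step 7
Reactants: 13 (1R,2S,5S)-5-[benzyl(dimethyl)silyl]-2-ethenyl-2-methyl-4-methylidenecyclohexan-1-ol
Product: 14 (1S,3R,4S)-4-ethenyl-4-methyl-6-methylidenecyclohexane-1,3-diol
Conditions: TBAF, THF, 0 °C; then H2O2 (30%), KHCO3, MeOH, rt
Reagents that add atoms: hydrogen peroxide, OO
Why: In this Tamao–Fleming oxidation fluoride cleaves the benzyl–Si bond and the peroxide-induced 1,2-shift from Si to O proceeds with retention, so the allylic hydroxyl should end cis to the other hydroxyl without touching the alkenes.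

Step 8
Reactants: 14 (1S,3R,4S)-4-ethenyl-4-methyl-6-methylidenecyclohexane-1,3-diol
Product: 15 (1S,2S,4R)-2,4-dichloro-1-ethenyl-1-methyl-5-methylidenecyclohexane
Conditions: PPh3, CCl4, MeCN, 0 to 60 °C
Reagents that add atoms: carbon tetrachloride, ClC(Cl)(Cl)Cl
Why: In the Appel reaction both alkoxyphosphonium ions should be displaced by chloride with inversion (SN2), placing the two chlorides cis to each other and to the vinyl group.

Step 9
Reactants: 15 (1S,2S,4R)-2,4-dichloro-1-ethenyl-1-methyl-5-methylidenecyclohexane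
Product: 16 (1R,2R,4S,5S)-2,4-dichloro-1-(chloromethyl)-5-ethenyl-5-methylcyclohexyl acetate
Conditions: NCS, AcOH, rt
Reagents that add atoms: N-chlorosuccinimide, O=C1CCC(=O)N1Cl; acetic acid, CC(=O)O
Why: Chloro-acetoxylation should occur only at the electron-richer 1,1-disubstituted alkene; chlorine adds from the equatorial face away from the axial vinyl and the allylic chloride, and Markovnikov anti-opening of the chloronium ion by acetic acid puts the acetate on the tertiary carbon cis to the ring chlorides.

Step 10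
Reactants: 16 (1R,2R,4S,5S)-2,4-dichloro-1-(chloromethyl)-5-ethenyl-5-methylcyclohexyl acetate
Product: 17 (1R,2R,4S,5S)-2,4-dichloro-1-(chloromethyl)-5-formyl-5-methylcyclohexyl acetate
Conditions: O3, CH2Cl2/MeOH, −78 °C; then Me2S
Reagents that add atoms: ozone, [O-][O+]=O
Why: Ozonolysis with reductive work-up should cleave the only remaining alkene to the non-enolisable aldehyde, the tertiary acetate preventing lactol formation.

Step 11
Reactants: 17 (1R,2R,4S,5S)-2,4-dichloro-1-(chloromethyl)-5-formyl-5-methylcyclohexyl acetate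
Product: 18 (1R,2R,4S,5S)-2,4-dichloro-5-[(E)-2-chloroethenyl]-1-(chloromethyl)-5-methylcyclohexyl acetate
Conditions: CrCl2, CHCl3, THF, 65 °C
Reagents that add atoms: chloroform, ClC(Cl)Cl
Why: Takai–Utimoto chloro-olefination through a gem-dichromium species should give the E-alkenyl chloride and tolerates the ester and the unactivated alkyl chlorides.

Step 12
Reactants: 18 (1R,2R,4S,5S)-2,4-dichloro-5-[(E)-2-chloroethenyl]-1-(chloromethyl)-5-methylcyclohexyl acetate
Product: 19 (1R,2R,4S,5S)-1-bromo-2,4-dichloro-1-(chloromethyl)-5-[(E)-2-chloroethenyl]-5-methylcyclohexane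
Conditions: TMSBr, ZnBr2 (cat.), CH2Cl2, −20 °C to rt
Reagents that add atoms: bromotrimethylsilane, C[Si](C)(C)Br
Why: Silyl-halide cleavage of the tertiary ester by alkyl–oxygen ionisation (SN1) is assisted by the antiperiplanar CH2–Cl as a chloronium ion, so bromide should enter at the tertiary carbon with retention, which is also the thermodynamically preferred axial-bromide epimer.

**Compound list**
1 | ethynylmagnesium bromide | C#C[Mg]Br | starting material
2 | 2,3-dibromoprop-1-ene | C=C(Br)CBr | starting material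
3 | 2-bromopent-1-en-4-yne | C=C(Br)CC#C | intermediate
4 | [(1E)-4-bromo-2-methylpenta-1,4-dien-1-yl]dimethylalumane | C[Al](C)/C=C(\C)CC(Br)=C | intermediate
5 | (2E)-5-bromo-3-methylhexa-2,5-dien-1-ol | OC/C=C(\C)CC(Br)=C | intermediate
6 | (2E)-3-methyl-5-(4,4,5,5-tetramethyl-1,3,2-dioxaborolan-2-yl)hexa-2,5-dien-1-ol | OC/C=C(\C)CC(=C)B1OC(C)(C)C(C)(C)O1 | intermediate
7 | 2,2'-[(2E)-3-methylhexa-2,5-diene-1,5-diyl]bis(4,4,5,5-tetramethyl-1,3,2-dioxaborolane) | CC1(C)OB(C/C=C(\C)CC(=C)B2OC(C)(C)C(C)(C)O2)OC1(C)C | intermediate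
8 | 3,3-diethoxyprop-1-yne | C#CC(OCC)OCC | starting material
9 | benzyl(dimethyl)silane | C[SiH](C)Cc1ccccc1 | starting material
10 | benzyl[(1E)-3,3-diethoxyprop-1-en-1-yl]dimethylsilane | CCOC(OCC)/C=C/[Si](C)(C)Cc1ccccc1 | intermediate
11 | (2E)-3-[benzyl(dimethyl)silyl]prop-2-enal | O=C/C=C/[Si](C)(C)Cc1ccccc1 | intermediate
12 | (3S,6E)-3-[benzyl(dimethyl)silyl]-6-methyl-4-methylidene-8-(4,4,5,5-tetramethyl-1,3,2-dioxaborolan-2-yl)oct-6-enal | O=CC[C@H]([Si](C)(C)Cc1ccccc1)C(=C)C/C(C)=C/CB1OC(C)(C)C(C)(C)O1 | intermediate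
13 | (1R,2S,5S)-5-[benzyl(dimethyl)silyl]-2-ethenyl-2-methyl-4-methylidenecyclohexan-1-ol | C[C@@]1(C=C)CC(=C)[C@@H]([Si](C)(C)Cc2ccccc2)C[C@H]1O | intermediate
14 | (1S,3R,4S)-4-ethenyl-4-methyl-6-methylidenecyclohexane-1,3-diol | C[C@@]1(C=C)CC(=C)[C@@H](O)C[C@H]1O | intermediate
15 | (1S,2S,4R)-2,4-dichloro-1-ethenyl-1-methyl-5-methylidenecyclohexane | C[C@@]1(C=C)CC(=C)[C@H](Cl)C[C@@H]1Cl | intermediate
16 | (1R,2R,4S,5S)-2,4-dichloro-1-(chloromethyl)-5-ethenyl-5-methylcyclohexyl acetate | C[C@@]1(C=C)C[C@@](OC(C)=O)(CCl)[C@H](Cl)C[C@@H]1Cl | intermediate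
17 | (1R,2R,4S,5S)-2,4-dichloro-1-(chloromethyl)-5-formyl-5-methylcyclohexyl acetate | C[C@@]1(C=O)C[C@@](OC(C)=O)(CCl)[C@H](Cl)C[C@@H]1Cl | intermediate
18 | (1R,2R,4S,5S)-2,4-dichloro-5-[(E)-2-chloroethenyl]-1-(chloromethyl)-5-methylcyclohexyl acetate | C[C@@]1(/C=C/Cl)C[C@@](OC(C)=O)(CCl)[C@H](Cl)C[C@@H]1Cl | intermediate
19 | (1R,2R,4S,5S)-1-bromo-2,4-dichloro-1-(chloromethyl)-5-[(E)-2-chloroethenyl]-5-methylcyclohexane | C[C@@]1(/C=C/Cl)C[C@@](Br)(CCl)[C@H](Cl)C[C@@H]1Cl | target

Total step count: 12. Longest linear sequence: 11 steps (steps 1–4, then 6–12).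

**Steps most likely to fail**

Step 6. The domino may break down through competing transmetalation or protodeboronation of the allylboronate, 1,2-addition to the enal, or allylboration of 11 before the conjugate addition. An axial preference of the allylic silyl group in the cyclisation would also erode the relay of configuration. The fallback separates the two events with known chemistry. It sets out from 6, which is acetylated (Ac2O, pyridine) to (2E)-3-methyl-5-(4,4,5,5-tetramethyl-1,3,2-dioxaborolan-2-yl)hexa-2,5-dien-1-yl acetate F1. Hayashi–Miyaura addition of F1 to 11 with the same rhodium–diene catalyst should give (2E,6S)-6-[benzyl(dimethyl)silyl]-3-methyl-5-methylidene-8-oxooct-2-en-1-yl acetate F2. Palladium-catalysed borylation of the allylic acetate (Pd2(dba)3, B2pin2, DMSO, 50 °C) then generates 12, which cyclises as it forms, and the route is rejoined at 13.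

Step 8. Backside displacement at the carbinol next to the quaternary carbon may be too slow, leading to elimination or a 1,2-shift, and the allylic carbinol may react with allylic transposition. The fallback handles the hindered centre by front-side delivery instead. It sets out from 13, which is oxidised with Dess–Martin periodinane to (2S,5S)-5-[benzyl(dimethyl)silyl]-2-ethenyl-2-methyl-4-methylidenecyclohexan-1-one F3. Equatorial hydride delivery with LiBH(s-Bu)3 should give the axial alcohol (1S,2S,5S)-5-[benzyl(dimethyl)silyl]-2-ethenyl-2-methyl-4-methylidenecyclohexan-1-ol F4. SOCl2 in dioxane (SNi, retention) gives benzyl[(1S,4S,5S)-5-chloro-4-ethenyl-4-methyl-2-methylidenecyclohexyl]dimethylsilane F5. Tamao–Fleming oxidation gives (1S,4S,5S)-5-chloro-4-ethenyl-4-methyl-2-methylidenecyclohexan-1-ol F6, and an Appel reaction at the allylic carbinol alone (inversion) rejoins the route at 15.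

Step 12. Ionisation may be followed by bromide capture at the primary carbon of the chloronium ion (halogen interchange), by elimination, or by capture from the wrong face. The fallback installs bromide by invertive epoxide opening. It sets out from 15, whose 1,1-disubstituted alkene is epoxidised with mCPBA from the equatorial face to (3S,4R,6S,7S)-4,6-dichloro-7-ethenyl-7-methyl-1-oxaspiro[2.5]octane F7. Ozonolysis gives (3S,4R,6S,7S)-4,6-dichloro-7-methyl-1-oxaspiro[2.5]octane-7-carbaldehyde F8, and Takai chloro-olefination gives (3S,4R,6S,7S)-4,6-dichloro-7-[(E)-2-chloroethenyl]-7-methyl-1-oxaspiro[2.5]octane F9. Anhydrous HBr (CH2Cl2, −78 °C) should open the epoxide at the tertiary carbon with inversion to [(1R,2R,4S,5S)-1-bromo-2,4-dichloro-5-[(E)-2-chloroethenyl]-5-methylcyclohexyl]methanol F10. An Appel reaction of the primary alcohol then arrives at 19.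

**Further compounds**
F1 | step 6 | (2E)-3-methyl-5-(4,4,5,5-tetramethyl-1,3,2-dioxaborolan-2-yl)hexa-2,5-dien-1-yl acetate | CC(=O)OC/C=C(\C)CC(=C)B1OC(C)(C)C(C)(C)O1
F2 | step 6 | (2E,6S)-6-[benzyl(dimethyl)silyl]-3-methyl-5-methylidene-8-oxooct-2-en-1-yl acetate | CC(=O)OC/C=C(\C)CC(=C)[C@@H]([Si](C)(C)Cc1ccccc1)CC=O
F3 | step 8 | (2S,5S)-5-[benzyl(dimethyl)silyl]-2-ethenyl-2-methyl-4-methylidenecyclohexan-1-one | C[C@@]1(C=C)CC(=C)[C@@H]([Si](C)(C)Cc2ccccc2)CC1=O
F4 | step 8 | (1S,2S,5S)-5-[benzyl(dimethyl)silyl]-2-ethenyl-2-methyl-4-methylidenecyclohexan-1-ol | C[C@@]1(C=C)CC(=C)[C@@H]([Si](C)(C)Cc2ccccc2)C[C@@H]1O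
F5 | step 8 | benzyl[(1S,4S,5S)-5-chloro-4-ethenyl-4-methyl-2-methylidenecyclohexyl]dimethylsilane | C[C@@]1(C=C)CC(=C)[C@@H]([Si](C)(C)Cc2ccccc2)C[C@@H]1Cl
F6 | step 8 | (1S,4S,5S)-5-chloro-4-ethenyl-4-methyl-2-methylidenecyclohexan-1-ol | C[C@@]1(C=C)CC(=C)[C@@H](O)C[C@@H]1Cl
F7 | step 12 | (3S,4R,6S,7S)-4,6-dichloro-7-ethenyl-7-methyl-1-oxaspiro[2.5]octane | C[C@@]1(C=C)C[C@]2(CO2)[C@H](Cl)C[C@@H]1Cl
F8 | step 12 | (3S,4R,6S,7S)-4,6-dichloro-7-methyl-1-oxaspiro[2.5]octane-7-carbaldehyde | C[C@@]1(C=O)C[C@]2(CO2)[C@H](Cl)C[C@@H]1Cl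
F9 | step 12 | (3S,4R,6S,7S)-4,6-dichloro-7-[(E)-2-chloroethenyl]-7-methyl-1-oxaspiro[2.5]octane | C[C@@]1(/C=C/Cl)C[C@]2(CO2)[C@H](Cl)C[C@@H]1Cl
F10 | step 12 | [(1R,2R,4S,5S)-1-bromo-2,4-dichloro-5-[(E)-2-chloroethenyl]-5-methylcyclohexyl]methanol | C[C@@]1(/C=C/Cl)C[C@@](Br)(CO)[C@H](Cl)C[C@@H]1Cl
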